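**Strategy.** The route rests on cutting the acyclic C8'–C9'–C10' triad of the side chain (ethyl/methyl at C10', hydroxyl at C9', carboxyl and C7' at C8') at C8'–C9' and C7'–C8'. The dihydropyranone ring is not involved and is joined last at C2'–C3'. In one operation a CHCl unit from dichloromethane is inserted into the C9'–B bond and a C3'–C7' Grignard reagent replaces chloride. This forms both bonds and the C8' centre and leaves boron on C8' for the carboxyl carbon. The precursor is the α-(4-methoxybenzyloxy) boronic ester of the (S)-sec-butyl unit with (S,S)-1,2-dicyclohexylethane-1,2-diol, made from methylboronic acid by two earlier homologations.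

Key step: step 7

Remarks on the chemistry:
- Locants: C1' is the ketone carbon on ring C3, C2'–C12' follow the chain, and the carboxyl carbon hangs on C8'; the ring is O1, C2–C6. The target is 6R,4'S,8'R,9'R,10'S.
- Hydrogenating dehydroacetic acid would give the ring as a racemate and hence both C6 epimers, so the 6R acetylpyranone is built from ethyl (R)-3-hydroxybutanoate.
- The (S,S)-diol on a methylboronate, with the nucleophiles in the order ethyl, alkoxide, C7' chain, gives 10'S, 9'R and 8'R.
- Protecting groups: C9'–O enters as a PMB ether, C3'–O is a TBS ether and the acid is a tert-butyl ester. The basic alkylation then meets no electrophilic ester, and one acid step unmasks everything.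
- Commercial starting materials are 1, 2, 4, 9 and 23.

**Route**

Step 1
Reactants: 1 methylboronic acid; 2 (1S,2S)-1,2-dicyclohexylethane-1,2-diol
Product: 3 (4S,5S)-4,5-dicyclohexyl-2-methyl-1,3,2-dioxaborolane
Conditions: MgSO4, Et2O, rt
Reagents that add atoms: none
Why: Condensation of a boronic acid with a 1,2-diol (boronic ester formation) is driven by the desiccant and touches no stereocenter.

Step 2
Reactants: 3 (4S,5S)-4,5-dicyclohexyl-2-methyl-1,3,2-dioxaborolane; 4 dichloromethane
Product: 6 (4S,5S)-2-[(2S)-butan-2-yl]-4,5-dicyclohexyl-1,3,2-dioxaborolane, via chloroethyl boronate 5 (not isolated)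
Conditions: 4 (3 equiv), LiN(iPr)2, THF, −40 °C; ZnCl2, −40 °C → rt; NH4Cl wash, crude 5; then EtMgBr, THF, −78 °C → rt
Reagents that add atoms: ethylmagnesium bromide, CC[Mg]Br
Why: This Matteson homologation inserts a CHCl unit into the C–B bond with the (S,S)-diol choosing the chloride that is lost (5, 1R), and the ethyl group then shifts from boron to carbon with inversion, which should set C10' as S.

Step 3
Reactants: 6 (4S,5S)-2-[(2S)-butan-2-yl]-4,5-dicyclohexyl-1,3,2-dioxaborolane; 4 dichloromethane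
Product: 8 (4S,5S)-4,5-dicyclohexyl-2-[(1S,2S)-1-[(4-methoxybenzyl)oxy]-2-methylbutyl]-1,3,2-dioxaborolane, via chloro boronate 7 (not isolated)
Conditions: 4 (3 equiv), LiN(iPr)2, THF, −40 °C; ZnCl2, −40 °C → rt; then 4-MeOC6H4CH2OH, NaH, THF/DMSO, 0 °C → rt
Reagents that add atoms: 4-methoxybenzyl alcohol, COc1ccc(CO)cc1
Why: A second Matteson homologation should give the (1R)-chloride 7 under control of the same diol, and the alkoxide then replaces chloride through a borate 1,2-shift with inversion, which places the C9' oxygen in the required sense.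

Step 4
Reactants: 9 (R)-3-bromo-2-methylpropan-1-ol
Product: 10 (R)-(3-bromo-2-methylpropoxy)(tert-butyl)dimethylsilane
Conditions: TBSCl, imidazole, CH2Cl2, 0 °C → rt
Reagents that add atoms: tert-butyldimethylsilyl chloride, CC(C)(C)[Si](C)(C)Cl
Why: Silyl ether formation under imidazole buffering protects the primary hydroxyl without the strong base that would close the bromo alcohol to an oxetane, and the stereocenter is not involved.

Step 5
Reactants: 10 (R)-(3-bromo-2-methylpropoxy)(tert-butyl)dimethylsilane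
Product: 12 (S)-5-[(tert-butyldimethylsilyl)oxy]-4-methylpentan-1-ol, via alkylmagnesium bromide 11 (not isolated)
Conditions: Mg, THF, rt → 40 °C; then oxirane, CuI (10 mol%), THF, −30 → 0 °C; aq. NH4Cl
Reagents that add atoms: oxirane, C1CO1
Why: Copper-catalysed Grignard opening of oxirane should give the primary alcohol extended by two carbons, with the methyl-bearing centre remote from the reacting carbon.

Step 6
Reactants: 12 (S)-5-[(tert-butyldimethylsilyl)oxy]-4-methylpentan-1-ol
Product: 13 (S)-[(5-bromo-2-methylpentyl)oxy](tert-butyl)dimethylsilane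
Conditions: CBr4, PPh3, CH2Cl2, 0 °C
Reagents that add atoms: carbon tetrabromide, BrC(Br)(Br)Br
Why: The Appel reaction converts the primary alcohol to the bromide under neutral conditions that a TBS ether tolerates.

Step 7
Reactants: 8 (4S,5S)-4,5-dicyclohexyl-2-[(1S,2S)-1-[(4-methoxybenzyl)oxy]-2-methylbutyl]-1,3,2-dioxaborolane; 4 dichloromethane; 13 (S)-[(5-bromo-2-methylpentyl)oxy](tert-butyl)dimethylsilane
Product: 16 (4S,5S)-4,5-dicyclohexyl-2-[(3S,4S,5R,9S)-10-[(tert-butyldimethylsilyl)oxy]-4-[(4-methoxybenzyl)oxy]-3,9-dimethyldecan-5-yl]-1,3,2-dioxaborolane, via alkylmagnesium bromide 14 (not isolated), via chloro boronate 15 (not isolated)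
Conditions: 13, Mg, THF, 40 °C (gives 14); 8, 4 (3 equiv), LiN(iPr)2, THF, −40 °C, then ZnCl2 (3 equiv), −40 °C → rt (gives 15, NH4Cl wash, used crude); then 14, THF, −78 °C → rt
Reagents that add atoms: none
Why: LiCHCl2 (from 4 and LiN(iPr)2) adds to boron of 8 and ZnCl2 promotes the 1,2-shift of C9' onto the new carbon with loss of one chloride to give 15, after which 14 adds to boron and its C7' carbon shifts to C8' with inversion, expelling the second chloride. The closest known reaction type is the Matteson homologation of chiral diol boronic esters, here on an α-alkoxy boronic ester and followed by Grignard substitution. No ring is closed, so no mode of closure arises. The new C8' centre is set by the C2-symmetric (S,S)-diol on boron, which decides which diastereotopic chloride of the borate is lost, and the stereospecific invertive second shift turns this into the 8'R arrangement, while C9' migrates with retention and C10' is untouched. The step needs selection of one chloride, no epimerisation of 15, and 1,2-shift in preference to β-elimination of the C9' ether; the diol secures the first, ZnCl2 (which binds free chloride and speeds the shift) the second, and the unhindered primary Grignard reagent at low temperature the third.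

Step 8
Reactants: 16 (4S,5S)-4,5-dicyclohexyl-2-[(3S,4S,5R,9S)-10-[(tert-butyldimethylsilyl)oxy]-4-[(4-methoxybenzyl)oxy]-3,9-dimethyldecan-5-yl]-1,3,2-dioxaborolane
Product: 18 (2S,6S)-7-[(tert-butyldimethylsilyl)oxy]-2-[(1R,2S)-1-[(4-methoxybenzyl)oxy]-2-methylbutyl]-6-methylheptan-1-ol, via homologated boronate 17 (not isolated)
Conditions: BrCH2Cl, n-BuLi, THF, −78 °C → rt; then 2 M NaOH, 30% H2O2, 0 °C → rt
Reagents that add atoms: bromochloromethane, ClCBr; hydrogen peroxide, OO
Why: LiCH2Cl made in situ adds to boron and the C8' group shifts with retention (Matteson chloromethyl homologation), and alkaline peroxide then oxidises the primary C–B bond to the alcohol, so C8' keeps its configuration.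

Step 9
Reactants: 18 (2S,6S)-7-[(tert-butyldimethylsilyl)oxy]-2-[(1R,2S)-1-[(4-methoxybenzyl)oxy]-2-methylbutyl]-6-methylheptan-1-ol
Product: 19 (2R,6S)-7-[(tert-butyldimethylsilyl)oxy]-2-[(1R,2S)-1-[(4-methoxybenzyl)oxy]-2-methylbutyl]-6-methylheptanoic acid
Conditions: TEMPO (cat.), PhI(OAc)2, MeCN/H2O, rt
Reagents that add atoms: water, O
Why: TEMPO/PhI(OAc)2 oxidation in wet acetonitrile takes the primary alcohol through the aldehyde hydrate to the acid under near-neutral conditions that should spare the PMB and TBS ethers and not epimerise C8'.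

Step 10
Reactants: 19 (2R,6S)-7-[(tert-butyldimethylsilyl)oxy]-2-[(1R,2S)-1-[(4-methoxybenzyl)oxy]-2-methylbutyl]-6-methylheptanoic acid
Product: 20 tert-butyl (2R,6S)-7-[(tert-butyldimethylsilyl)oxy]-2-[(1R,2S)-1-[(4-methoxybenzyl)oxy]-2-methylbutyl]-6-methylheptanoate
Conditions: tert-butyl 2,2,2-trichloroacetimidate, CH2Cl2/cyclohexane, rt
Reagents that add atoms: tert-butyl 2,2,2-trichloroacetimidate, CC(C)(C)OC(=N)C(Cl)(Cl)Cl
Why: Imidate esterification alkylates the carboxylic acid without base or activation of the hindered carboxyl, so C8' is not at risk.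

Step 11
Reactants: 20 tert-butyl (2R,6S)-7-[(tert-butyldimethylsilyl)oxy]-2-[(1R,2S)-1-[(4-methoxybenzyl)oxy]-2-methylbutyl]-6-methylheptanoate
Product: 21 tert-butyl (2R,6S)-7-hydroxy-2-[(1R,2S)-1-[(4-methoxybenzyl)oxy]-2-methylbutyl]-6-methylheptanoate
Conditions: HF·pyridine, THF/pyridine, 0 °C → rt
Reagents that add atoms: none
Why: Fluoride-mediated desilylation removes the primary TBS ether while the PMB ether and tert-butyl ester are stable and no strong base is present to eliminate the β-alkoxy ester.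

Step 12
Reactants: 21 tert-butyl (2R,6S)-7-hydroxy-2-[(1R,2S)-1-[(4-methoxybenzyl)oxy]-2-methylbutyl]-6-methylheptanoate
Product: 22 tert-butyl (2R,6S)-7-iodo-2-[(1R,2S)-1-[(4-methoxybenzyl)oxy]-2-methylbutyl]-6-methylheptanoate
Conditions: I2, PPh3, imidazole, CH2Cl2, 0 °C → rt
Reagents that add atoms: iodine, II
Why: Appel-type iodination turns the primary alcohol into the iodide by SN2 at C3' without touching the C4' centre.

Step 13
Reactants: 23 ethyl (R)-3-hydroxybutanoate
Product: 24 tert-butyl (R)-5-hydroxy-3-oxohexanoate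
Conditions: tert-butyl acetate, LiN(iPr)2 (3.5 equiv each), THF, −78 → −30 °C; aq. NH4Cl
Reagents that add atoms: tert-butyl acetate, CC(=O)OC(C)(C)C
Why: In this crossed Claisen condensation the excess lithium enolate of tert-butyl acetate acylates on the ethyl ester of the lithium alkoxide, and the carbinol centre is not involved.

Step 14
Reactants: 24 tert-butyl (R)-5-hydroxy-3-oxohexanoate
Product: 25 (R)-4-hydroxy-6-methyl-5,6-dihydro-2H-pyran-2-one
Conditions: CF3CO2H, CH2Cl2, rt
Reagents that add atoms: none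
Why: Acidolysis of the tert-butyl ester and lactonisation of the δ-hydroxy β-keto acid should give the six-membered keto lactone with C6 unchanged as R.

Step 15
Reactants: 25 (R)-4-hydroxy-6-methyl-5,6-dihydro-2H-pyran-2-one
Product: 27 (R)-3-acetyl-4-hydroxy-6-methyl-5,6-dihydro-2H-pyran-2-one, via enol acetate 26 (not isolated)
Conditions: AcOH, DCC, DMAP (1.2 equiv), CH2Cl2, 0 °C → rt
Reagents that add atoms: acetic acid, CC(=O)O
Why: DCC activates acetic acid for O-acylation of the enol and DMAP then transfers the acyl group to C3 (Fries-type O-to-C acyl migration), driven by the chelated tricarbonyl.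

Step 16
Reactants: 22 tert-butyl (2R,6S)-7-iodo-2-[(1R,2S)-1-[(4-methoxybenzyl)oxy]-2-methylbutyl]-6-methylheptanoate; 27 (R)-3-acetyl-4-hydroxy-6-methyl-5,6-dihydro-2H-pyran-2-one
Product: 29 tert-butyl (2R,6S)-9-[(6R)-4-hydroxy-6-methyl-2-oxo-5,6-dihydro-2H-pyran-3-yl]-2-[(1R,2S)-1-[(4-methoxybenzyl)oxy]-2-methylbutyl]-6-methyl-9-oxononanoate, via dilithium dienolate 28 (not isolated)
Conditions: 27 (2.5 equiv), LiN(iPr)2 (5.3 equiv), THF, −78 → 0 °C; then 22, DMPU, 0 °C → rt; 1 M HCl
Reagents that add atoms: none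
Why: Double deprotonation gives a dianion whose last-formed terminal carbanion on the acetyl group is the most nucleophilic site and should be alkylated by the primary iodide (γ-alkylation of a β-dicarbonyl dianion), while the hindered tert-butyl ester of 22 resists attack and no stereocenter is involved.

Step 17
Reactants: 29 tert-butyl (2R,6S)-9-[(6R)-4-hydroxy-6-methyl-2-oxo-5,6-dihydro-2H-pyran-3-yl]-2-[(1R,2S)-1-[(4-methoxybenzyl)oxy]-2-methylbutyl]-6-methyl-9-oxononanoate
Product: 30 (2R,6S)-2-[(1R,2S)-1-hydroxy-2-methylbutyl]-9-[(6R)-4-hydroxy-6-methyl-2-oxo-5,6-dihydro-2H-pyran-3-yl]-6-methyl-9-oxononanoic acid (CNP0392340.1)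
Conditions: CF3CO2H, anisole, CH2Cl2, 0 °C → rt
Reagents that add atoms: none
Why: Trifluoroacetic acid ionises both the tert-butyl ester and the 4-methoxybenzyl ether (acidolysis), anisole traps the benzyl cation, and neither the β-hydroxy acid nor the enolised tricarbonyl should be labile under these conditions.

**Compound list**

1 | methylboronic acid | CB(O)O | starting material
2 | (1S,2S)-1,2-dicyclohexylethane-1,2-diol | O[C@@H](C1CCCCC1)[C@H](C1CCCCC1)O | starting material
3 | (4S,5S)-4,5-dicyclohexyl-2-methyl-1,3,2-dioxaborolane | CB1O[C@@H](C2CCCCC2)[C@H](C2CCCCC2)O1 | intermediate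
4 | dichloromethane | ClCCl | starting material
5 | (4S,5S)-2-[(1R)-1-chloroethyl]-4,5-dicyclohexyl-1,3,2-dioxaborolane | C[C@H](Cl)B1O[C@@H](C2CCCCC2)[C@H](C2CCCCC2)O1 | intermediate (not isolated)
6 | (4S,5S)-2-[(2S)-butan-2-yl]-4,5-dicyclohexyl-1,3,2-dioxaborolane | CC[C@H](C)B1O[C@@H](C2CCCCC2)[C@H](C2CCCCC2)O1 | intermediate
7 | (4S,5S)-2-[(1R,2S)-1-chloro-2-methylbutyl]-4,5-dicyclohexyl-1,3,2-dioxaborolane | CC[C@H](C)[C@H](Cl)B1O[C@@H](C2CCCCC2)[C@H](C2CCCCC2)O1 | intermediate (not isolated)
8 | (4S,5S)-4,5-dicyclohexyl-2-[(1S,2S)-1-[(4-methoxybenzyl)oxy]-2-methylbutyl]-1,3,2-dioxaborolane | CC[C@H](C)[C@@H](OCc1ccc(OC)cc1)B1O[C@@H](C2CCCCC2)[C@H](C2CCCCC2)O1 | intermediate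
9 | (R)-3-bromo-2-methylpropan-1-ol | BrC[C@H](C)CO | starting material
10 | (R)-(3-bromo-2-methylpropoxy)(tert-butyl)dimethylsilane | BrC[C@H](C)CO[Si](C)(C)C(C)(C)C | intermediate
11 | [(R)-3-[(tert-butyldimethylsilyl)oxy]-2-methylpropyl]magnesium bromide | Br[Mg]C[C@H](C)CO[Si](C)(C)C(C)(C)C | intermediate (not isolated)
12 | (S)-5-[(tert-butyldimethylsilyl)oxy]-4-methylpentan-1-ol | OCCC[C@H](C)CO[Si](C)(C)C(C)(C)C | intermediate
13 | (S)-[(5-bromo-2-methylpentyl)oxy](tert-butyl)dimethylsilane | BrCCC[C@H](C)CO[Si](C)(C)C(C)(C)C | intermediate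
14 | [(S)-5-[(tert-butyldimethylsilyl)oxy]-4-methylpentyl]magnesium bromide | Br[Mg]CCC[C@H](C)CO[Si](C)(C)C(C)(C)C | intermediate (not isolated)
15 | (4S,5S)-2-[(1R,2R,3S)-1-chloro-2-[(4-methoxybenzyl)oxy]-3-methylpentyl]-4,5-dicyclohexyl-1,3,2-dioxaborolane | CC[C@H](C)[C@@H](OCc1ccc(OC)cc1)[C@H](Cl)B1O[C@@H](C2CCCCC2)[C@H](C2CCCCC2)O1 | intermediate (not isolated)
16 | (4S,5S)-4,5-dicyclohexyl-2-[(3S,4S,5R,9S)-10-[(tert-butyldimethylsilyl)oxy]-4-[(4-methoxybenzyl)oxy]-3,9-dimethyldecan-5-yl]-1,3,2-dioxaborolane | CC[C@H](C)[C@@H](OCc1ccc(OC)cc1)[C@@H](CCC[C@H](C)CO[Si](C)(C)C(C)(C)C)B1O[C@@H](C2CCCCC2)[C@H](C2CCCCC2)O1 | intermediate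
17 | (4S,5S)-4,5-dicyclohexyl-2-{(2R,6S)-7-[(tert-butyldimethylsilyl)oxy]-2-[(1R,2S)-1-[(4-methoxybenzyl)oxy]-2-methylbutyl]-6-methylheptyl}-1,3,2-dioxaborolane | CC[C@H](C)[C@@H](OCc1ccc(OC)cc1)[C@@H](CCC[C@H](C)CO[Si](C)(C)C(C)(C)C)CB1O[C@@H](C2CCCCC2)[C@H](C2CCCCC2)O1 | intermediate (not isolated)
18 | (2S,6S)-7-[(tert-butyldimethylsilyl)oxy]-2-[(1R,2S)-1-[(4-methoxybenzyl)oxy]-2-methylbutyl]-6-methylheptan-1-ol | CC[C@H](C)[C@@H](OCc1ccc(OC)cc1)[C@@H](CCC[C@H](C)CO[Si](C)(C)C(C)(C)C)CO | intermediate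
19 | (2R,6S)-7-[(tert-butyldimethylsilyl)oxy]-2-[(1R,2S)-1-[(4-methoxybenzyl)oxy]-2-methylbutyl]-6-methylheptanoic acid | CC[C@H](C)[C@@H](OCc1ccc(OC)cc1)[C@@H](CCC[C@H](C)CO[Si](C)(C)C(C)(C)C)C(=O)O | intermediate
20 | tert-butyl (2R,6S)-7-[(tert-butyldimethylsilyl)oxy]-2-[(1R,2S)-1-[(4-methoxybenzyl)oxy]-2-methylbutyl]-6-methylheptanoate | CC[C@H](C)[C@@H](OCc1ccc(OC)cc1)[C@@H](CCC[C@H](C)CO[Si](C)(C)C(C)(C)C)C(=O)OC(C)(C)C | intermediate
21 | tert-butyl (2R,6S)-7-hydroxy-2-[(1R,2S)-1-[(4-methoxybenzyl)oxy]-2-methylbutyl]-6-methylheptanoate | CC[C@H](C)[C@@H](OCc1ccc(OC)cc1)[C@@H](CCC[C@H](C)CO)C(=O)OC(C)(C)C | intermediate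
22 | tert-butyl (2R,6S)-7-iodo-2-[(1R,2S)-1-[(4-methoxybenzyl)oxy]-2-methylbutyl]-6-methylheptanoate | CC[C@H](C)[C@@H](OCc1ccc(OC)cc1)[C@@H](CCC[C@H](C)CI)C(=O)OC(C)(C)C | intermediate
23 | ethyl (R)-3-hydroxybutanoate | CCOC(=O)C[C@@H](C)O | starting material
24 | tert-butyl (R)-5-hydroxy-3-oxohexanoate | CC(C)(C)OC(=O)CC(=O)C[C@@H](C)O | intermediate
25 | (R)-4-hydroxy-6-methyl-5,6-dihydro-2H-pyran-2-one | O=C1C=C(O)C[C@@H](C)O1 | intermediate
26 | (R)-6-methyl-2-oxo-5,6-dihydro-2H-pyran-4-yl acetate | CC(=O)OC1=CC(=O)O[C@H](C)C1 | intermediate (not isolated)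
27 | (R)-3-acetyl-4-hydroxy-6-methyl-5,6-dihydro-2H-pyran-2-one | CC(=O)C1=C(O)C[C@@H](C)OC1=O | intermediate
28 | dilithium dienolate of 27 (acetyl CH2 and O4 deprotonated) | [Li+].[Li+].C=C([O-])C1=C([O-])C[C@@H](C)OC1=O | intermediate (not isolated)
29 | tert-butyl (2R,6S)-9-[(6R)-4-hydroxy-6-methyl-2-oxo-5,6-dihydro-2H-pyran-3-yl]-2-[(1R,2S)-1-[(4-methoxybenzyl)oxy]-2-methylbutyl]-6-methyl-9-oxononanoate | CC[C@H](C)[C@@H](OCc1ccc(OC)cc1)[C@@H](CCC[C@H](C)CCC(=O)C1=C(O)C[C@@H](C)OC1=O)C(=O)OC(C)(C)C | intermediate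
30 | (2R,6S)-2-[(1R,2S)-1-hydroxy-2-methylbutyl]-9-[(6R)-4-hydroxy-6-methyl-2-oxo-5,6-dihydro-2H-pyran-3-yl]-6-methyl-9-oxononanoic acid | CC[C@H](C)[C@@H](O)[C@@H](CCC[C@H](C)CCC(=O)C1=C(O)C[C@@H](C)OC1=O)C(=O)O | target

**Step count**

Total: 17 steps. Longest linear sequence: 11 steps (from 1 through steps 1–3, 7–12, 16, 17; equally from 9 through steps 4–12, 16, 17).

**Steps most likely to fail**

1. Step 7 (key step). What may go wrong: slow carbenoid insertion at the hindered, oxygen-bearing C9'–B bond; chloride-induced epimerisation of 15 before it is substituted; and fragmentation of the Grignard-derived borate by β-elimination of the C9' ether in place of the 1,2-shift. The fallback sets out from 14 (with 8 as partner) and comes back at 16. Grignard reagent 14 is trapped with paraformaldehyde to give (S)-6-[(tert-butyldimethylsilyl)oxy]-5-methylhexan-1-ol F1. N,N-Diisopropylcarbamoyl chloride and Et3N convert this into the N,N-diisopropylcarbamate F2. Deprotonation with s-BuLi/(−)-sparteine in Et2O at −78 °C should give the configurationally stable (S)-lithiated carbamate F3. Boronic ester 8 adds to it with retention to give the lithium borate F4, and warming with MgBr2·OEt2 should induce the 1,2-shift of C9' with inversion at C8' and loss of the carbamate, giving 16. Here C8' comes from the carbamate carbon and its configuration from the sparteine-directed deprotonation. No dichloromethyl insertion at C9' and no chloro borate with a β-ether are needed.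

2. Step 16. What may go wrong: competing deprotonation at ring C5 or O-alkylation of the ambident dianion, and slow SN2 at the β-branched C3' iodide that leaves time for proton transfer from the ester α-position. The fallback sets out from 22 (with 25 as partner) and comes back at 29. The dianion of acetic acid (LiN(iPr)2, THF/DMPU) is alkylated by 22 to give (4S,8R,9R,10S)-8-(tert-butoxycarbonyl)-9-[(4-methoxybenzyl)oxy]-4,10-dimethyldodecanoic acid F5. DCC/DMAP coupling of F5 with 25 gives the enol ester F6, which DMAP should rearrange (Fries-type O-to-C acyl shift) to 29. The ring is then attached by acylation at C3 and not by alkylation at C2', so the regiochemistry of a pyranone dianion no longer matters.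

3. Step 8. What may go wrong: β-elimination of the C9' ether from the chloromethyl borate of the hindered secondary boronic ester, or an incomplete 1,2-shift, so that unhomologated boronic ester is carried into the oxidation. The fallback sets out from 16 and comes back at 19. Insertion with LiCHCl2/ZnCl2 (the reaction class already used in steps 2, 3 and 7) gives the α-chloro boronic ester F7. NaClO2 (NaH2PO4, 2-methylbut-2-ene, t-BuOH/H2O) should oxidise F7 directly to acid 19. The carboxyl carbon then arrives at the aldehyde oxidation level, and 17, 18 and the alcohol oxidation are bypassed.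

**Further compounds**

F1 | step 7 | (S)-6-[(tert-butyldimethylsilyl)oxy]-5-methylhexan-1-ol | OCCCC[C@H](C)CO[Si](C)(C)C(C)(C)C
F2 | step 7 | (S)-6-[(tert-butyldimethylsilyl)oxy]-5-methylhexyl N,N-diisopropylcarbamate | CC(C)N(C(C)C)C(=O)OCCCC[C@H](C)CO[Si](C)(C)C(C)(C)C
F3 | step 7 | (1S,5S)-6-[(tert-butyldimethylsilyl)oxy]-1-lithio-5-methylhexyl N,N-diisopropylcarbamate (as its (−)-sparteine complex) | CC(C)N(C(C)C)C(=O)O[C@@H]([Li])CCC[C@H](C)CO[Si](C)(C)C(C)(C)C
F4 | step 7 | lithium borate formed from F3 and 8 | [Li+].CC[C@H](C)[C@@H](OCc1ccc(OC)cc1)[B-]1(O[C@@H](C2CCCCC2)[C@H](C2CCCCC2)O1)[C@H](OC(=O)N(C(C)C)C(C)C)CCC[C@H](C)CO[Si](C)(C)C(C)(C)C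
F5 | step 16 | (4S,8R,9R,10S)-8-(tert-butoxycarbonyl)-9-[(4-methoxybenzyl)oxy]-4,10-dimethyldodecanoic acid | CC[C@H](C)[C@@H](OCc1ccc(OC)cc1)[C@@H](CCC[C@H](C)CCC(=O)O)C(=O)OC(C)(C)C
F6 | step 16 | (R)-6-methyl-2-oxo-5,6-dihydro-2H-pyran-4-yl ester of F5 | CC[C@H](C)[C@@H](OCc1ccc(OC)cc1)[C@@H](CCC[C@H](C)CCC(=O)OC1=CC(=O)O[C@H](C)C1)C(=O)OC(C)(C)C
F7 | step 8 | α-chloro boronic ester from 16 by CHCl insertion into the C8'–B bond, (S,S)-diol retained | CC[C@H](C)[C@@H](OCc1ccc(OC)cc1)[C@@H](CCC[C@H](C)CO[Si](C)(C)C(C)(C)C)[C@H](Cl)B1O[C@@H](C2CCCCC2)[C@H](C2CCCCC2)O1
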